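**Assumption:** the target SMILES describes the centrosymmetric (meso) α-truxillic-type cyclobutane. The two pyronyl groups are 1,3-trans, the two aryl groups are 2,4-trans, and each pyronyl is cis to one neighbouring aryl and trans to the other. The compound is therefore achiral and only relative configuration has to be controlled.

## Retrosynthetic overview

1. Target 16 ⇒ bis(4-hydroxy-2-pyrone) 14 by removing the two phenol benzyl groups and the two O4-methyl groups.
2. Feature: in each pyrone (O1, C2–C6), C6 (the carbon bonded to the cyclobutane) and C5 are the two carbons of an alkyne, and O1 is the ester carbonyl oxygen of a tert-butyl β-keto ester. Cutting both O1–C6 bonds turns 14 into the bis(tert-butyl 3-oxopent-4-ynoate) 13.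
3. 13 ⇒ bis-ynal 9 + two tert-butyl acetate (aldol, then oxidation); 9 ⇒ dialdehyde 6 (Corey–Fuchs homologation with DMF quench).
4. 6 ⇒ 4,4'-dihydroxy-α-truxillic acid 2 ⇒ two molecules of p-coumaric acid (head-to-tail solid-state [2+2] photodimerisation).
5. Ring order: the cyclobutane first (step 1, all four stereocentres), then both pyrone rings in one operation (step 9).

Key step: step 9

## Route

Step 1
Reactants: 1 p-coumaric acid (two molecules)
Product: 2 (1α,2α,3β,4β)-2,4-bis(4-hydroxyphenyl)cyclobutane-1,3-dicarboxylic acid (4,4'-dihydroxy-α-truxillic acid)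
Conditions: hν (medium-pressure Hg lamp, Pyrex filter), finely ground crystals suspended in hexane, rt
Reagents that add atoms: p-coumaric acid (the second molecule of 1) O=C(O)/C=C/c1ccc(O)cc1
Why: Topochemical [2+2] photocycloaddition of two molecules of 1: in the crystal the acid molecules stack head-to-tail across inversion centres with parallel C=C bonds within the Schmidt distance, so the lattice sets all four stereocentres at once and should deliver the centrosymmetric α-truxillic isomer.

Step 2
Reactants: 2 4,4'-dihydroxy-α-truxillic acid; 3 benzyl bromide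
Product: 4 dibenzyl (1α,2α,3β,4β)-2,4-bis[4-(benzyloxy)phenyl]cyclobutane-1,3-dicarboxylate
Conditions: BnBr (4.4 equiv), K2CO3, DMF, rt
Reagents that add atoms: benzyl bromide (three further molecules of 3) BrCc1ccccc1.BrCc1ccccc1.BrCc1ccccc1
Why: Carbonate-mediated SN2 O-alkylation (Williamson etherification of the two phenoxides and alkylation of the two carboxylates, four benzyl bromide molecules in all) should cap all four acidic OH groups in one operation, and the ring stereocentres are safe because the acids react as carboxylates and K2CO3 does not enolise the resulting esters at room temperature.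

Step 3
Reactants: 4 tetrabenzyl compound
Product: 5 [(1α,2α,3β,4β)-2,4-bis[4-(benzyloxy)phenyl]cyclobutane-1,3-diyl]dimethanol
Conditions: LiAlH4, THF, 0 °C to rt; Fieser work-up
Reagents that add atoms: none
Why: Hydride reduction of both benzyl esters to primary alcohols (LiAlH4 ester reduction) leaves the aryl benzyl ethers intact, and the transient aldehydes are reduced faster than they can enolise, so the ring configuration is kept.

Step 4
Reactants: 5 diol
Product: 6 (1α,2α,3β,4β)-2,4-bis[4-(benzyloxy)phenyl]cyclobutane-1,3-dicarbaldehyde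
Conditions: Dess–Martin periodinane (2.4 equiv), CH2Cl2, 0 °C to rt; cold aq. Na2S2O3/NaHCO3 wash; used crude without chromatography
Reagents that add atoms: none
Why: Dess–Martin oxidation is base-free and runs at or below room temperature, so both primary alcohols should become aldehydes without enolisation of the adjacent ring stereocentres, and the 1,3-trans arrangement prevents lactol formation at the half-oxidised stage.

Step 5
Reactants: 6 dialdehyde
Product: 7 (1α,2α,3β,4β)-1,3-bis(2,2-dibromovinyl)-2,4-bis[4-(benzyloxy)phenyl]cyclobutane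
Conditions: CBr4 (4 equiv), PPh3 (8 equiv), CH2Cl2, 0 °C
Reagents that add atoms: carbon tetrabromide (2 equiv) BrC(Br)(Br)Br.BrC(Br)(Br)Br
Why: First stage of the Corey–Fuchs homologation (Ramirez dibromo-olefination): the ylide Ph3P=CBr2 formed in situ olefinates each aldehyde under neutral conditions, which removes the epimerisable formyl groups without exposing them to base.

Step 6
Reactants: 7 bis(dibromoalkene)
Product: 9 bis(prop-2-ynal) on the α-truxillic cyclobutane core, via dilithium bis-acetylide 8 (not isolated)
Conditions: n-BuLi (4.4 equiv), THF, −78 °C; DMF (excess), −78 to 0 °C; inverse quench into cold aq. KH2PO4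
Reagents that add atoms: N,N-dimethylformamide (2 equiv) CN(C)C=O.CN(C)C=O
Why: Second stage of the Corey–Fuchs reaction: bromine–lithium exchange with Fritsch–Buttenberg–Wiechell 1,2-shift and deprotonation gives the lithium acetylide on each arm, one DMF per arm formylates it at carbon, and the phosphate quench releases the ynal without amine-induced decomposition.

Step 7
Reactants: 9 bis-ynal; 10 tert-butyl acetate
Product: 12 di-tert-butyl bis(3-hydroxypent-4-ynoate) on the cyclobutane core (mixture of carbinol epimers), via lithium enolate of tert-butyl acetate 11 (not isolated)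
Conditions: LiN(i-Pr)2 (2.4 equiv), 10 (2.4 equiv), THF, −78 °C; then 9, −78 °C; aq. NH4Cl
Reagents that add atoms: tert-butyl acetate (the second molecule of 10) CC(=O)OC(C)(C)C
Why: Aldol addition of the preformed lithium ester enolate, one per aldehyde, to the unhindered alkynyl aldehydes proceeds by 1,2-attack at −78 °C, faster than deprotonation of the remote ring C–H; the two new carbinol centres form unselectively, which does not matter because step 8 oxidises them.

Step 8
Reactants: 12 bis(β-hydroxy ester)
Product: 13 di-tert-butyl 5,5'-{(1α,2α,3β,4β)-2,4-bis[4-(benzyloxy)phenyl]cyclobutane-1,3-diyl}bis(3-oxopent-4-ynoate)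
Conditions: Dess–Martin periodinane (slight excess per OH), CH2Cl2, 0 °C to rt
Reagents that add atoms: none
Why: Dess–Martin oxidation of the two propargylic secondary alcohols should give the ynone β-keto esters under neutral conditions that the tert-butyl esters, benzyl ethers and electrophilic ynones tolerate, and it erases the carbinol stereocentres.

Step 9
Reactants: 13 bis(tert-butyl 3-oxopent-4-ynoate)
Product: 14 6,6'-{(1α,2α,3β,4β)-2,4-bis[4-(benzyloxy)phenyl]cyclobutane-1,3-diyl}bis(4-hydroxy-2H-pyran-2-one)
Conditions: (Ph3P)AuNTf2 (10 mol%), MeNO2/AcOH 4:1, rt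
Reagents that add atoms: none
Why: The cationic monovalent gold centre π-activates each ynone triple bond, the carbonyl oxygen of the tert-butyl ester attacks the cyclobutane-bound alkyne carbon anti to gold to form the O1–C6 bond, the resulting tert-butyl oxocarbenium ion loses isobutene to leave the lactone carbonyl, and protodeauration at C5 with enolisation of the C4 ketone gives the 4-hydroxy-2-pyrone. This is the known gold-catalysed cycloisomerisation of tert-butyl 3-oxoalk-4-ynoates to 4-hydroxy-2-pyrones, run here on two identical arms in one flask. Each of the two pyrone rings closes in the 6-endo-dig mode through its O1–C6 bond. No stereocentre is formed; the four cyclobutane centres are spectators, and the base-free, weakly acidic medium leaves the propargylic ring C–H bonds untouched, so isomerisation through allenyl ketones is not expected. The step needs 6-endo O-attack to win over 5-exo attack at the carbon next to the ketone and over hydroarylation by the cis-disposed aryl ring. The first is secured by the ynone polarisation, which makes the cyclobutane-bound carbon the electrophilic β-position, and the second by the para-benzyloxy group, which leaves the ring carbons ortho to the cyclobutane meta to oxygen and therefore unactivated.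

Step 10
Reactants: 14 bis(4-hydroxy-2-pyrone)
Product: 15 6,6'-{(1α,2α,3β,4β)-2,4-bis[4-(benzyloxy)phenyl]cyclobutane-1,3-diyl}bis(4-methoxy-2H-pyran-2-one)
Conditions: Me2SO4 (2.5 equiv), K2CO3, acetone, 40 °C
Reagents that add atoms: dimethyl sulfate (2 equiv) COS(=O)(=O)OC.COS(=O)(=O)OC
Why: O-Alkylation of the vinylogous acid: each pyronate anion is methylated by the hard electrophile dimethyl sulfate at O4, the site that keeps the 2-pyrone conjugation, as in the standard methylation of 4-hydroxy-6-alkyl-2-pyrones, while the phenols stay masked as benzyl ethers and carbonate is too weak to deprotonate the ring C–H bonds.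

Step 11
Reactants: 15 bis(4-methoxy-2-pyrone) bis(benzyl ether)
Product: 16 6,6'-[(1α,2α,3β,4β)-2,4-bis(4-hydroxyphenyl)cyclobutane-1,3-diyl]bis(4-methoxy-2H-pyran-2-one) (target)
Conditions: H2 (1 atm), 10% Pd/C, EtOAc/THF, rt; stopped after two equivalents of H2
Reagents that add atoms: none
Why: Heterogeneous hydrogenolysis of the two aryl benzyl ethers (benzylic C–O cleavage on palladium) is fast at ambient pressure, whereas the 4-methoxy-2-pyrone rings, a motif that survives hydrogenation of styryl double bonds in kavalactone-type pyrones, and the cyclobutane should remain intact.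

## Compound list

1 | p-coumaric acid, (E)-3-(4-hydroxyphenyl)prop-2-enoic acid | O=C(O)/C=C/c1ccc(O)cc1 | starting material
2 | (1α,2α,3β,4β)-2,4-bis(4-hydroxyphenyl)cyclobutane-1,3-dicarboxylic acid (4,4'-dihydroxy-α-truxillic acid) | OC(=O)[C@H]1[C@H](c2ccc(O)cc2)[C@H](C(=O)O)[C@H]1c1ccc(O)cc1 | intermediate
3 | benzyl bromide | BrCc1ccccc1 | starting material
4 | dibenzyl (1α,2α,3β,4β)-2,4-bis[4-(benzyloxy)phenyl]cyclobutane-1,3-dicarboxylate | O=C(OCc1ccccc1)[C@H]1[C@H](c2ccc(OCc3ccccc3)cc2)[C@H](C(=O)OCc2ccccc2)[C@H]1c1ccc(OCc2ccccc2)cc1 | intermediate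
5 | [(1α,2α,3β,4β)-2,4-bis[4-(benzyloxy)phenyl]cyclobutane-1,3-diyl]dimethanol | OC[C@H]1[C@H](c2ccc(OCc3ccccc3)cc2)[C@H](CO)[C@H]1c1ccc(OCc2ccccc2)cc1 | intermediate
6 | (1α,2α,3β,4β)-2,4-bis[4-(benzyloxy)phenyl]cyclobutane-1,3-dicarbaldehyde | O=C[C@H]1[C@H](c2ccc(OCc3ccccc3)cc2)[C@H](C=O)[C@H]1c1ccc(OCc2ccccc2)cc1 | intermediate
7 | (1α,2α,3β,4β)-1,3-bis(2,2-dibromovinyl)-2,4-bis[4-(benzyloxy)phenyl]cyclobutane | BrC(Br)=C[C@H]1[C@H](c2ccc(OCc3ccccc3)cc2)[C@H](C=C(Br)Br)[C@H]1c1ccc(OCc2ccccc2)cc1 | intermediate
8 | dilithium bis-acetylide of (1α,2α,3β,4β)-1,3-diethynyl-2,4-bis[4-(benzyloxy)phenyl]cyclobutane | [Li]C#C[C@H]1[C@H](c2ccc(OCc3ccccc3)cc2)[C@H](C#C[Li])[C@H]1c1ccc(OCc2ccccc2)cc1 | intermediate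
9 | 3,3'-{(1α,2α,3β,4β)-2,4-bis[4-(benzyloxy)phenyl]cyclobutane-1,3-diyl}bis(prop-2-ynal) | O=CC#C[C@H]1[C@H](c2ccc(OCc3ccccc3)cc2)[C@H](C#CC=O)[C@H]1c1ccc(OCc2ccccc2)cc1 | intermediate
10 | tert-butyl acetate | CC(=O)OC(C)(C)C | starting material
11 | lithium enolate of tert-butyl acetate | C=C(O[Li])OC(C)(C)C | intermediate
12 | di-tert-butyl 5,5'-{(1α,2α,3β,4β)-2,4-bis[4-(benzyloxy)phenyl]cyclobutane-1,3-diyl}bis(3-hydroxypent-4-ynoate), carbinol carbons as a mixture of epimers | CC(C)(C)OC(=O)CC(O)C#C[C@H]1[C@H](c2ccc(OCc3ccccc3)cc2)[C@H](C#CC(O)CC(=O)OC(C)(C)C)[C@H]1c1ccc(OCc2ccccc2)cc1 | intermediate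
13 | di-tert-butyl 5,5'-{(1α,2α,3β,4β)-2,4-bis[4-(benzyloxy)phenyl]cyclobutane-1,3-diyl}bis(3-oxopent-4-ynoate) | CC(C)(C)OC(=O)CC(=O)C#C[C@H]1[C@H](c2ccc(OCc3ccccc3)cc2)[C@H](C#CC(=O)CC(=O)OC(C)(C)C)[C@H]1c1ccc(OCc2ccccc2)cc1 | intermediate
14 | 6,6'-{(1α,2α,3β,4β)-2,4-bis[4-(benzyloxy)phenyl]cyclobutane-1,3-diyl}bis(4-hydroxy-2H-pyran-2-one) | Oc1cc(=O)oc([C@H]2[C@H](c3ccc(OCc4ccccc4)cc3)[C@H](c3cc(O)cc(=O)o3)[C@H]2c2ccc(OCc3ccccc3)cc2)c1 | intermediate
15 | 6,6'-{(1α,2α,3β,4β)-2,4-bis[4-(benzyloxy)phenyl]cyclobutane-1,3-diyl}bis(4-methoxy-2H-pyran-2-one) | COc1cc(=O)oc([C@H]2[C@H](c3ccc(OCc4ccccc4)cc3)[C@H](c3cc(OC)cc(=O)o3)[C@H]2c2ccc(OCc3ccccc3)cc2)c1 | intermediate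
16 | 6,6'-[(1α,2α,3β,4β)-2,4-bis(4-hydroxyphenyl)cyclobutane-1,3-diyl]bis(4-methoxy-2H-pyran-2-one) | COc1cc(=O)oc([C@H]2[C@H](c3ccc(O)cc3)[C@H](c3cc(OC)cc(=O)o3)[C@H]2c2ccc(O)cc2)c1 | target

## Step count and risks

Total step count: 11. Longest linear sequence: 11 steps (1 to 16).

**Steps most likely to fail**

1. Step 9 (twofold gold cyclisation). The reaction may stall after the first ring closure. The gold-activated ynone may also be diverted into hydration or hydroarylation, or the tert-butyl ester may be lost before cyclisation and the β-keto acid decarboxylate.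
   Fallback: this sets out from dialdehyde 6 and builds each pyrone by the acylketene route. The O-trimethylsilyl dienol ether derived from 2,2,6-trimethyl-4H-1,3-dioxin-4-one is added to 6 in a vinylogous Mukaiyama aldol reaction (BF3·OEt2, CH2Cl2, −78 °C), which keeps the aldehyde away from base. After aqueous work-up this should give the bis(δ-hydroxy dioxinone) F1 as a mixture of carbinol epimers. Dess–Martin oxidation should give the bis(β-keto dioxinone) F2. Heating F2 in toluene at 110 °C should expel acetone by retro-hetero-Diels–Alder reaction, and the acylketene is trapped by the enol oxygen of the neighbouring ketone. This closes both 4-hydroxy-2-pyrone rings and rejoins the route at 14. The ring carbons are α to a ketone in F2, so it would be kept free of base and thermolysed promptly.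

2. Step 4 (dialdehyde). Enolisation of the formyl-bearing ring carbons during oxidation, work-up or any contact with silica would epimerise one centre and erode the 1,3-trans relationship. The two arrangements are of similar energy, so no thermodynamic correction is available.
   Fallback: this sets out from tetraester 4 and reaches the aldehyde by partial reduction instead of oxidation. Saponification (LiOH, THF/MeOH/H2O, rt) should give the 2,4-bis[4-(benzyloxy)phenyl]cyclobutane-1,3-dicarboxylic acid F3. Activation with carbonyldiimidazole and coupling with N,O-dimethylhydroxylamine hydrochloride should give the bis(Weinreb amide) F4. Reduction with i-Bu2AlH in THF at −78 °C holds each carbonyl as a stable chelated tetrahedral intermediate, and a cold tartaric acid quench releases dialdehyde 6. The aldehyde is then carried directly into step 5.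

3. Step 11 (debenzylation). Hydrogen may saturate the pyrone C5=C6 double bond in competition with benzyl ether cleavage, giving dihydropyrone by-products.
   Fallback: this sets out from 15 and replaces hydrogenolysis by Lewis-acid dealkylation. BCl3 with pentamethylbenzene as a non-basic benzyl-cation scavenger in CH2Cl2 at −78 °C should cleave both aryl benzyl ethers and return directly to 16. The 4-methoxy groups cannot chelate boron with the C2 carbonyl (1,3-disposed exocyclic oxygens), so they should survive the short low-temperature exposure.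

## Further compounds

F1 | step 9 | 6,6'-{[(1α,2α,3β,4β)-2,4-bis[4-(benzyloxy)phenyl]cyclobutane-1,3-diyl]bis(2-hydroxyethane-2,1-diyl)}bis(2,2-dimethyl-4H-1,3-dioxin-4-one), carbinol carbons as a mixture of epimers | CC1(C)OC(=O)C=C(CC(O)[C@H]2[C@H](c3ccc(OCc4ccccc4)cc3)[C@H](C(O)CC3=CC(=O)OC(C)(C)O3)[C@H]2c2ccc(OCc3ccccc3)cc2)O1
F2 | step 9 | 6,6'-{[(1α,2α,3β,4β)-2,4-bis[4-(benzyloxy)phenyl]cyclobutane-1,3-diyl]bis(2-oxoethane-2,1-diyl)}bis(2,2-dimethyl-4H-1,3-dioxin-4-one) | CC1(C)OC(=O)C=C(CC(=O)[C@H]2[C@H](c3ccc(OCc4ccccc4)cc3)[C@H](C(=O)CC3=CC(=O)OC(C)(C)O3)[C@H]2c2ccc(OCc3ccccc3)cc2)O1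
F3 | step 4 | (1α,2α,3β,4β)-2,4-bis[4-(benzyloxy)phenyl]cyclobutane-1,3-dicarboxylic acid | OC(=O)[C@H]1[C@H](c2ccc(OCc3ccccc3)cc2)[C@H](C(=O)O)[C@H]1c1ccc(OCc2ccccc2)cc1
F4 | step 4 | (1α,2α,3β,4β)-2,4-bis[4-(benzyloxy)phenyl]-N1,N3-dimethoxy-N1,N3-dimethylcyclobutane-1,3-dicarboxamide | CON(C)C(=O)[C@H]1[C@H](c2ccc(OCc3ccccc3)cc2)[C@H](C(=O)N(C)OC)[C@H]1c1ccc(OCc2ccccc2)cc1
F0 | step 11 | none | none
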